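**Plan**

- Retrosynthesis: the diaryl ether bond C2–O–C4' is cut last, by returning ring B from the C2 oxygen to the carboxyl oxygen of ring A (retro-Smiles), which leaves an aryl ester. The ester C(=O)–O bond and the C1–C6 bond of ring A are then cut together, giving a diketo-dioxinone (ring A as an open chain) and a ring B phenol.
- Enabling feature: ring A carries carboxyl at C1, oxygen at C2 and C4 and heptyl at C6, the pattern of a folded 3,5,7-trioxotetradecanoate. In ring B the ether carbon C4' is para to the C1' carboxyl, so an ester on the C4' oxygen is activated for ipso attack by the C2 oxygen of ring A.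
- Forward, fragments: octanoyl chloride and 2,2,6-trimethyl-1,3-dioxin-4-one give diketo-dioxinone 7 (steps 1–3). Vanillic acid gives ring B phenol 23 through an amide that directs metalation to both of its ortho positions (steps 4–13).
- Forward, assembly: ring A is built on the C4' oxygen of 23 by acylketene capture and aldol aromatisation (step 14). Its C4 hydroxyl is methylated, ring B is moved to the C2 oxygen, and the benzyl groups are removed (steps 15–17).
- Stereochemistry: the target has no stereocentre and no double-bond geometry, so nothing has to be controlled.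

Key step: step 14

Remark: locants C1–C6 refer to ring A (C1 bears the carboxyl group) and primed locants to ring B (C1' bears its carboxyl group); polyketone intermediates are drawn as keto tautomers although they will be largely enolised.

**Route**

Step 1
Reactants: 1 octanoyl chloride
Product: 2 N-methoxy-N-methyloctanamide
Conditions: MeNH(OMe)·HCl, K2CO3, CH2Cl2/H2O, 0 °C to rt
Reagents that add atoms: N,O-dimethylhydroxylamine hydrochloride, CNOC.Cl
Why: Schotten–Baumann acylation of the hydroxylamine nitrogen by the acid chloride is fast in the two-phase system and gives an amide that acylates carbanions once only.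

Step 2
Reactants: 3 2,2,6-trimethyl-4H-1,3-dioxin-4-one
Product: 5 2,2-dimethyl-6-(2-oxopropyl)-4H-1,3-dioxin-4-one, via lithium dienolate 4 (not isolated)
Conditions: LiN(SiMe3)2, THF, −78 °C; then AcCl (0.5 equiv), −78 to −20 °C
Reagents that add atoms: acetyl chloride, CC(=O)Cl
Why: LiN(SiMe3)2 deprotonates the C6 methyl group to the cross-conjugated dienolate 4, which is acylated by acetyl chloride at its exocyclic carbon (vinylogous Claisen-type C-acylation), half an equivalent of electrophile being used because the more acidic product consumes a second equivalent of 4.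

Step 3
Reactants: 5 2,2-dimethyl-6-(2-oxopropyl)-4H-1,3-dioxin-4-one; 2 N-methoxy-N-methyloctanamide
Product: 7 6-(2,4-dioxoundecyl)-2,2-dimethyl-4H-1,3-dioxin-4-one, via dilithium dienolate 6 (not isolated)
Conditions: LiN(iPr)2 (3 equiv), THF, −78 °C; then 2, −78 to −20 °C; aq HCl
Reagents that add atoms: none
Why: LiN(iPr)2 converts 5 into dianion 6, whose terminal, least stabilised carbanion attacks the N-methoxy-N-methylamide in a crossed Claisen condensation that stops at the ketone because the chelated adduct does not collapse before the quench.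

Step 4
Reactants: 8 vanillic acid
Product: 9 N,N-diethyl-4-hydroxy-3-methoxybenzamide
Conditions: Et2NH, iPrN=C=NiPr, HOBt, DMF, 0 °C to rt
Reagents that add atoms: diethylamine, CCNCC
Why: Carbodiimide/HOBt amide coupling, in which the secondary amine captures the activated acid far faster than the phenol does, gives the tertiary amide that later directs both ring metalations.

Step 5
Reactants: 9 N,N-diethyl-4-hydroxy-3-methoxybenzamide
Product: 10 N,N-diethyl-3-methoxy-4-[(triisopropylsilyl)oxy]benzamide
Conditions: iPr3SiCl, imidazole, DMF, rt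
Reagents that add atoms: chlorotriisopropylsilane, CC(C)[Si](Cl)(C(C)C)C(C)C
Why: Silylation of the phenol with a hindered chlorosilane gives an ether that withstands alkyllithiums and, being bulky and non-coordinating, keeps metalation away from C5.

Step 6
Reactants: 10 N,N-diethyl-3-methoxy-4-[(triisopropylsilyl)oxy]benzamide
Product: 12 N,N-diethyl-3-methoxy-2-methyl-4-[(triisopropylsilyl)oxy]benzamide, via C2 aryllithium 11 (not isolated)
Conditions: s-BuLi, TMEDA, THF, −78 °C; then MeI, −78 °C to rt
Reagents that add atoms: iodomethane, CI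
Why: Directed ortho-metalation, in which the amide and the methoxy group act together on the C2 proton lying between them, should give aryllithium 11, which iodomethane alkylates.

Step 7
Reactants: 12 N,N-diethyl-3-methoxy-2-methyl-4-[(triisopropylsilyl)oxy]benzamide; 13 1-iodohexane
Product: 15 N,N-diethyl-2-heptyl-3-methoxy-4-[(triisopropylsilyl)oxy]benzamide, via benzylic organolithium 14 (not isolated)
Conditions: LiN(iPr)2, THF, −78 °C; then 13, −78 °C to rt
Reagents that add atoms: none
Why: Lateral lithiation, in which LiN(iPr)2 (too weak to metalate the ring) removes a proton from the ortho methyl group, gives the amide-stabilised benzylic anion 14, which the primary iodide alkylates in an SN2 reaction to complete the heptyl chain.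

Step 8
Reactants: 15 N,N-diethyl-2-heptyl-3-methoxy-4-[(triisopropylsilyl)oxy]benzamide
Product: 18 N,N-diethyl-2-heptyl-6-hydroxy-3-methoxy-4-[(triisopropylsilyl)oxy]benzamide, via C6 aryllithium 16 (not isolated), via dimethyl arylboronate 17 (not isolated)
Conditions: s-BuLi, TMEDA, THF, −78 °C; B(OMe)3, −78 °C to rt; then H2O2, AcOH, 0 °C to rt
Reagents that add atoms: hydrogen peroxide, OO
Why: A second directed ortho-metalation under kinetic conditions should take the only ring proton left ortho to the amide (C6) in preference to the hindered secondary benzylic protons, and borylation followed by the oxidative aryl shift from boron to oxygen turns the C–Li bond into C–OH.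

Step 9
Reactants: 18 N,N-diethyl-2-heptyl-6-hydroxy-3-methoxy-4-[(triisopropylsilyl)oxy]benzamide
Product: 19 6-(benzyloxy)-N,N-diethyl-2-heptyl-3-methoxy-4-[(triisopropylsilyl)oxy]benzamide
Conditions: BnBr, K2CO3, acetone, reflux
Reagents that add atoms: benzyl bromide, BrCc1ccccc1
Why: Williamson etherification of the phenol with benzyl bromide under mild carbonate conditions should leave the aryl silyl ether intact.

Step 10
Reactants: 19 6-(benzyloxy)-N,N-diethyl-2-heptyl-3-methoxy-4-[(triisopropylsilyl)oxy]benzamide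
Product: 20 2-(benzyloxy)-6-heptyl-5-methoxy-4-[(triisopropylsilyl)oxy]benzaldehyde
Conditions: Cp2Zr(H)Cl, THF, rt; aqueous work-up
Reagents that add atoms: none
Why: Cp2Zr(H)Cl transfers one hydride to the carbonyl carbon of a tertiary amide and the aldehyde is set free only on aqueous work-up, so this chemoselective amide-to-aldehyde reduction avoids the harsh hydrolysis that a doubly ortho-substituted diethylamide would need.

Step 11
Reactants: 20 2-(benzyloxy)-6-heptyl-5-methoxy-4-[(triisopropylsilyl)oxy]benzaldehyde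
Product: 21 2-(benzyloxy)-6-heptyl-5-methoxy-4-[(triisopropylsilyl)oxy]benzoic acid
Conditions: NaClO2, NaH2PO4, 2-methyl-2-butene, t-BuOH/H2O, rt
Reagents that add atoms: sodium chlorite, [Na+].[O-]Cl=O
Why: Pinnick oxidation converts the hindered aldehyde into the acid while 2-methyl-2-butene traps the HOCl formed, protecting the electron-rich ring from chlorination.

Step 12
Reactants: 21 2-(benzyloxy)-6-heptyl-5-methoxy-4-[(triisopropylsilyl)oxy]benzoic acid
Product: 22 benzyl 2-(benzyloxy)-6-heptyl-5-methoxy-4-[(triisopropylsilyl)oxy]benzoate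
Conditions: BnBr, KHCO3, DMF, rt
Reagents that add atoms: benzyl bromide, BrCc1ccccc1
Why: O-Alkylation of the carboxylate with benzyl bromide (SN2 at the benzylic carbon) esterifies the acid without requiring attack at its hindered carbonyl group.

Step 13
Reactants: 22 benzyl 2-(benzyloxy)-6-heptyl-5-methoxy-4-[(triisopropylsilyl)oxy]benzoate
Product: 23 benzyl 2-(benzyloxy)-6-heptyl-4-hydroxy-5-methoxybenzoate
Conditions: Bu4NF, AcOH, THF, 0 °C
Reagents that add atoms: none
Why: Fluoride-induced cleavage of the aryl silyl ether, buffered with acetic acid so that the benzyl ester and ether are untouched, frees the C4' phenol.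

Step 14
Reactants: 7 6-(2,4-dioxoundecyl)-2,2-dimethyl-4H-1,3-dioxin-4-one; 23 benzyl 2-(benzyloxy)-6-heptyl-4-hydroxy-5-methoxybenzoate
Product: 27 benzyl 2-(benzyloxy)-6-heptyl-4-[(6-heptyl-2,4-dihydroxybenzoyl)oxy]-5-methoxybenzoate, via acylketene 24 (not isolated), via aryl triketo ester 25 (not isolated), via cyclic aldol 26 (not isolated)
Conditions: 7 (1.3 equiv), PhMe, 110 °C; then Et3N, CH2Cl2, rt; then HCl, dioxane, rt
Reagents that add atoms: none
Why: Heating 7 causes a retro-hetero-Diels–Alder loss of acetone to acylketene 24, whose ketene carbon is captured under neutral conditions by the only free hydroxyl of 23 (the C4' phenol) to give the aryl 3,5,7-trioxo ester 25, so the hindered acyl–oxygen bond is made without activating a doubly ortho-substituted acid. Et3N then enolises 25 and the carbon between ester and ketone (the future C1) adds to the heptyl ketone (the future C6) in a 6-(enolexo)-exo-trig aldol closure that forms the C1–C6 bond and ring A as the cyclic aldol 26, which HCl dehydrates and which tautomerises to the resorcylate 27. The closest known chemistry is the thermolysis of diketo-dioxinones in the presence of alcohols followed by base- then acid-mediated aldol aromatisation to 6-alkyl-2,4-dihydroxybenzoates, together with the capture of dioxinone-derived acylketenes by phenols. No stereocentre is created in the product, the two centres of 26 being lost on aromatisation. The step needs the fold to run through the aldol mode and not through Claisen-type C-acylation or lactonisation with loss of the aryloxide: the future C1 is a doubly activated carbon that can reach only the heptyl ketone through a six-membered transition state, and a weak, non-nucleophilic amine base at room temperature, with acid added only after ring closure, should keep the aryl ester intact.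

Step 15
Reactants: 27 benzyl 2-(benzyloxy)-6-heptyl-4-[(6-heptyl-2,4-dihydroxybenzoyl)oxy]-5-methoxybenzoate
Product: 28 benzyl 2-(benzyloxy)-6-heptyl-4-[(6-heptyl-2-hydroxy-4-methoxybenzoyl)oxy]-5-methoxybenzoate
Conditions: Me3SiCHN2, iPr2NEt, MeOH/MeCN, rt
Reagents that add atoms: trimethylsilyldiazomethane, C[Si](C)(C)C=[N+]=[N-]
Why: O-Methylation with a diazoalkane is selective for the C4 hydroxyl, which is the more acidic and is not hydrogen-bonded, whereas the C2 hydroxyl is held by the ester carbonyl and stays free for the next step.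

Step 16
Reactants: 28 benzyl 2-(benzyloxy)-6-heptyl-4-[(6-heptyl-2-hydroxy-4-methoxybenzoyl)oxy]-5-methoxybenzoate
Product: 30 2-{5-(benzyloxy)-4-[(benzyloxy)carbonyl]-3-heptyl-2-methoxyphenoxy}-6-heptyl-4-methoxybenzoic acid, via spiro Meisenheimer adduct 29 (not isolated)
Conditions: K2CO3 (dry), DMSO, rt to 50 °C; then aq HCl
Reagents that add atoms: none
Why: Smiles rearrangement, in which K2CO3 ionises the chelated C2 hydroxyl of ring A and the phenoxide attacks C4' of ring B at the ipso position through the six-membered spiro adduct 29 (its charge taken up by the para benzyl ester at C1'), ends with cleavage of the C4'–O(acyl) bond to release the poorly nucleophilic ring A carboxylate, which makes the aryl shift irreversible.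

Step 17
Reactants: 30 2-{5-(benzyloxy)-4-[(benzyloxy)carbonyl]-3-heptyl-2-methoxyphenoxy}-6-heptyl-4-methoxybenzoic acid
Product: 31 4-(2-carboxy-3-heptyl-5-methoxyphenoxy)-6-heptyl-2-hydroxy-5-methoxybenzoic acid (CNP0151337.0)
Conditions: H2 (1 atm), Pd/C, EtOAc/EtOH, rt
Reagents that add atoms: none
Why: Catalytic hydrogenolysis cleaves the benzyl ether and the benzyl ester to the phenol and the acid while the diaryl ether, the methyl ethers and the free carboxyl group are inert under these conditions.

**Compound list**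

1 | octanoyl chloride | CCCCCCCC(=O)Cl | starting material
2 | N-methoxy-N-methyloctanamide | CCCCCCCC(=O)N(C)OC | intermediate
3 | 2,2,6-trimethyl-4H-1,3-dioxin-4-one | CC1=CC(=O)OC(C)(C)O1 | starting material
4 | lithium dienolate of 3 (lithium 2,2-dimethyl-6-methylidene-1,3-dioxin-4-olate) | C=C1C=C(O[Li])OC(C)(C)O1 | intermediate
5 | 2,2-dimethyl-6-(2-oxopropyl)-4H-1,3-dioxin-4-one | CC(=O)CC1=CC(=O)OC(C)(C)O1 | intermediate
6 | dilithium dienolate of 5 (lithiated at the terminal methyl and as the enolate) | [Li]CC(O[Li])=CC1=CC(=O)OC(C)(C)O1 | intermediate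
7 | 6-(2,4-dioxoundecyl)-2,2-dimethyl-4H-1,3-dioxin-4-one | CCCCCCCC(=O)CC(=O)CC1=CC(=O)OC(C)(C)O1 | intermediate
8 | vanillic acid (4-hydroxy-3-methoxybenzoic acid) | COc1cc(C(=O)O)ccc1O | starting material
9 | N,N-diethyl-4-hydroxy-3-methoxybenzamide | CCN(CC)C(=O)c1ccc(O)c(OC)c1 | intermediate
10 | N,N-diethyl-3-methoxy-4-[(triisopropylsilyl)oxy]benzamide | CCN(CC)C(=O)c1ccc(O[Si](C(C)C)(C(C)C)C(C)C)c(OC)c1 | intermediate
11 | C2 aryllithium of 10 | CCN(CC)C(=O)c1ccc(O[Si](C(C)C)(C(C)C)C(C)C)c(OC)c1[Li] | intermediate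
12 | N,N-diethyl-3-methoxy-2-methyl-4-[(triisopropylsilyl)oxy]benzamide | CCN(CC)C(=O)c1ccc(O[Si](C(C)C)(C(C)C)C(C)C)c(OC)c1C | intermediate
13 | 1-iodohexane | CCCCCCI | starting material
14 | benzylic organolithium of 12 | CCN(CC)C(=O)c1ccc(O[Si](C(C)C)(C(C)C)C(C)C)c(OC)c1C[Li] | intermediate
15 | N,N-diethyl-2-heptyl-3-methoxy-4-[(triisopropylsilyl)oxy]benzamide | CCCCCCCc1c(OC)c(O[Si](C(C)C)(C(C)C)C(C)C)ccc1C(=O)N(CC)CC | intermediate
16 | C6 aryllithium of 15 | CCCCCCCc1c(OC)c(O[Si](C(C)C)(C(C)C)C(C)C)cc([Li])c1C(=O)N(CC)CC | intermediate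
17 | dimethyl arylboronate at C6 of 15 | CCCCCCCc1c(OC)c(O[Si](C(C)C)(C(C)C)C(C)C)cc(B(OC)OC)c1C(=O)N(CC)CC | intermediate
18 | N,N-diethyl-2-heptyl-6-hydroxy-3-methoxy-4-[(triisopropylsilyl)oxy]benzamide | CCCCCCCc1c(OC)c(O[Si](C(C)C)(C(C)C)C(C)C)cc(O)c1C(=O)N(CC)CC | intermediate
19 | 6-(benzyloxy)-N,N-diethyl-2-heptyl-3-methoxy-4-[(triisopropylsilyl)oxy]benzamide | CCCCCCCc1c(OC)c(O[Si](C(C)C)(C(C)C)C(C)C)cc(OCc2ccccc2)c1C(=O)N(CC)CC | intermediate
20 | 2-(benzyloxy)-6-heptyl-5-methoxy-4-[(triisopropylsilyl)oxy]benzaldehyde | CCCCCCCc1c(OC)c(O[Si](C(C)C)(C(C)C)C(C)C)cc(OCc2ccccc2)c1C=O | intermediate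
21 | 2-(benzyloxy)-6-heptyl-5-methoxy-4-[(triisopropylsilyl)oxy]benzoic acid | CCCCCCCc1c(OC)c(O[Si](C(C)C)(C(C)C)C(C)C)cc(OCc2ccccc2)c1C(=O)O | intermediate
22 | benzyl 2-(benzyloxy)-6-heptyl-5-methoxy-4-[(triisopropylsilyl)oxy]benzoate | CCCCCCCc1c(OC)c(O[Si](C(C)C)(C(C)C)C(C)C)cc(OCc2ccccc2)c1C(=O)OCc1ccccc1 | intermediate
23 | benzyl 2-(benzyloxy)-6-heptyl-4-hydroxy-5-methoxybenzoate (ring B phenol) | CCCCCCCc1c(OC)c(O)cc(OCc2ccccc2)c1C(=O)OCc1ccccc1 | intermediate
24 | acylketene 3,5,7-trioxotetradec-1-en-1-one | CCCCCCCC(=O)CC(=O)CC(=O)C=C=O | intermediate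
25 | benzyl 2-(benzyloxy)-6-heptyl-5-methoxy-4-[(3,5,7-trioxotetradecanoyl)oxy]benzoate | CCCCCCCC(=O)CC(=O)CC(=O)CC(=O)Oc1cc(OCc2ccccc2)c(C(=O)OCc2ccccc2)c(CCCCCCC)c1OC | intermediate
26 | benzyl 2-(benzyloxy)-6-heptyl-4-[(2-heptyl-2-hydroxy-4,6-dioxocyclohexane-1-carbonyl)oxy]-5-methoxybenzoate (cyclic aldol, mixture of diastereomers) | CCCCCCCC1(O)CC(=O)CC(=O)C1C(=O)Oc1cc(OCc2ccccc2)c(C(=O)OCc2ccccc2)c(CCCCCCC)c1OC | intermediate
27 | benzyl 2-(benzyloxy)-6-heptyl-4-[(6-heptyl-2,4-dihydroxybenzoyl)oxy]-5-methoxybenzoate | CCCCCCCc1cc(O)cc(O)c1C(=O)Oc1cc(OCc2ccccc2)c(C(=O)OCc2ccccc2)c(CCCCCCC)c1OC | intermediate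
28 | benzyl 2-(benzyloxy)-6-heptyl-4-[(6-heptyl-2-hydroxy-4-methoxybenzoyl)oxy]-5-methoxybenzoate | CCCCCCCc1cc(OC)cc(O)c1C(=O)Oc1cc(OCc2ccccc2)c(C(=O)OCc2ccccc2)c(CCCCCCC)c1OC | intermediate
29 | spiro Meisenheimer adduct (potassium salt; spiro carbon C4' bonded to the acyl oxygen and to the C2 oxygen of ring A, charge on the ring B ester enolate) | CCCCCCCc1cc(OC)cc2OC3(OC(=O)c12)C=C(OCc1ccccc1)C(=C([O-])OCc1ccccc1)C(CCCCCCC)=C3OC.[K+] | intermediate
30 | 2-{5-(benzyloxy)-4-[(benzyloxy)carbonyl]-3-heptyl-2-methoxyphenoxy}-6-heptyl-4-methoxybenzoic acid | CCCCCCCc1cc(OC)cc(Oc2cc(OCc3ccccc3)c(C(=O)OCc3ccccc3)c(CCCCCCC)c2OC)c1C(=O)O | intermediate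
31 | 4-(2-carboxy-3-heptyl-5-methoxyphenoxy)-6-heptyl-2-hydroxy-5-methoxybenzoic acid (CNP0151337.0) | CCCCCCCc1cc(OC)cc(Oc2cc(O)c(C(=O)O)c(CCCCCCC)c2OC)c1C(=O)O | target

**Step count and risks**

Total steps: 17. Longest linear sequence: 14 steps (steps 4–17, from vanillic acid).

Steps most likely to fail:

1. Step 14. The acylketene may cyclise on itself before the electron-poor phenol captures it. The aryl triketo ester may also expel the aryloxide by lactonisation or Claisen-type C-acylation instead of closing by the aldol mode. Fallback, setting out from 7 and coming back at 28: 7 would be heated with benzyl alcohol in toluene, a primary alcohol being the most reliable partner for the ketene, to give benzyl 3,5,7-trioxotetradecanoate F1. Et3N should close it to benzyl 2-heptyl-2-hydroxy-4,6-dioxocyclohexane-1-carboxylate F2, and HCl should dehydrate this to benzyl 6-heptyl-2,4-dihydroxybenzoate F3. Methylation with Me3SiCHN2 as in step 15 would give benzyl 6-heptyl-2-hydroxy-4-methoxybenzoate F4, and hydrogenolysis (H2, Pd/C) 6-heptyl-2-hydroxy-4-methoxybenzoic acid F5. F5 would then be joined to phenol 23 with (CF3CO)2O in toluene through the mixed anhydride, which gives 28 directly. Ring A is still made by the polyketide fold, but the ester bond is made by conventional acylation.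

2. Step 16. The benzyl ester at C1', twisted out of the ring plane by its two ortho substituents, may stabilise the spiro adduct too weakly. Ipso attack would then be slow, and base-induced cleavage of the aryl ester would compete with the aryl shift. Fallback, setting out from 20 and coming back at 31: ring B would be carried at the aldehyde oxidation level, because a formyl group at C1' stays in the ring plane and is the stronger acceptor. Bu4NF/AcOH on 20 would give 2-(benzyloxy)-6-heptyl-4-hydroxy-5-methoxybenzaldehyde F6. Thermolysis with 7 as in step 14 would give 5-(benzyloxy)-4-formyl-3-heptyl-2-methoxyphenyl 3,5,7-trioxotetradecanoate F7, then with Et3N the cyclic aldol 5-(benzyloxy)-4-formyl-3-heptyl-2-methoxyphenyl 2-heptyl-2-hydroxy-4,6-dioxocyclohexane-1-carboxylate F8, and with HCl 5-(benzyloxy)-4-formyl-3-heptyl-2-methoxyphenyl 6-heptyl-2,4-dihydroxybenzoate F9. Me3SiCHN2 would give 5-(benzyloxy)-4-formyl-3-heptyl-2-methoxyphenyl 6-heptyl-2-hydroxy-4-methoxybenzoate F10. K2CO3 in DMSO should then give 2-[5-(benzyloxy)-4-formyl-3-heptyl-2-methoxyphenoxy]-6-heptyl-4-methoxybenzoic acid F11. Pinnick oxidation would give 2-(benzyloxy)-4-(2-carboxy-3-heptyl-5-methoxyphenoxy)-6-heptyl-5-methoxybenzoic acid F12, and hydrogenolysis of its single benzyl ether would give 31.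

3. Step 8. Deprotonation at the benzylic CH2 of the heptyl chain (lateral metalation) may compete with ring metalation at C6, so that boron and then oxygen end up on the side chain. Fallback, setting out from 15 and coming back at aryllithium 16: NBS in MeCN should brominate 15 para to the methoxy group, by electrophilic aromatic substitution instead of deprotonation, to give 6-bromo-N,N-diethyl-2-heptyl-3-methoxy-4-[(triisopropylsilyl)oxy]benzamide F13. Bromine–lithium exchange with n-BuLi at −78 °C, which is faster than any proton removal, would then deliver 16 for the borylation and oxidation of step 8.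

**Further compounds**

F1 | step 14 | benzyl 3,5,7-trioxotetradecanoate | CCCCCCCC(=O)CC(=O)CC(=O)CC(=O)OCc1ccccc1
F2 | step 14 | benzyl 2-heptyl-2-hydroxy-4,6-dioxocyclohexane-1-carboxylate | CCCCCCCC1(O)CC(=O)CC(=O)C1C(=O)OCc1ccccc1
F3 | step 14 | benzyl 6-heptyl-2,4-dihydroxybenzoate | CCCCCCCc1cc(O)cc(O)c1C(=O)OCc1ccccc1
F4 | step 14 | benzyl 6-heptyl-2-hydroxy-4-methoxybenzoate | CCCCCCCc1cc(OC)cc(O)c1C(=O)OCc1ccccc1
F5 | step 14 | 6-heptyl-2-hydroxy-4-methoxybenzoic acid | CCCCCCCc1cc(OC)cc(O)c1C(=O)O
F6 | step 16 | 2-(benzyloxy)-6-heptyl-4-hydroxy-5-methoxybenzaldehyde | CCCCCCCc1c(OC)c(O)cc(OCc2ccccc2)c1C=O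
F7 | step 16 | 5-(benzyloxy)-4-formyl-3-heptyl-2-methoxyphenyl 3,5,7-trioxotetradecanoate | CCCCCCCC(=O)CC(=O)CC(=O)CC(=O)Oc1cc(OCc2ccccc2)c(C=O)c(CCCCCCC)c1OC
F8 | step 16 | 5-(benzyloxy)-4-formyl-3-heptyl-2-methoxyphenyl 2-heptyl-2-hydroxy-4,6-dioxocyclohexane-1-carboxylate | CCCCCCCC1(O)CC(=O)CC(=O)C1C(=O)Oc1cc(OCc2ccccc2)c(C=O)c(CCCCCCC)c1OC
F9 | step 16 | 5-(benzyloxy)-4-formyl-3-heptyl-2-methoxyphenyl 6-heptyl-2,4-dihydroxybenzoate | CCCCCCCc1cc(O)cc(O)c1C(=O)Oc1cc(OCc2ccccc2)c(C=O)c(CCCCCCC)c1OC
F10 | step 16 | 5-(benzyloxy)-4-formyl-3-heptyl-2-methoxyphenyl 6-heptyl-2-hydroxy-4-methoxybenzoate | CCCCCCCc1cc(OC)cc(O)c1C(=O)Oc1cc(OCc2ccccc2)c(C=O)c(CCCCCCC)c1OC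
F11 | step 16 | 2-[5-(benzyloxy)-4-formyl-3-heptyl-2-methoxyphenoxy]-6-heptyl-4-methoxybenzoic acid | CCCCCCCc1cc(OC)cc(Oc2cc(OCc3ccccc3)c(C=O)c(CCCCCCC)c2OC)c1C(=O)O
F12 | step 16 | 2-(benzyloxy)-4-(2-carboxy-3-heptyl-5-methoxyphenoxy)-6-heptyl-5-methoxybenzoic acid | CCCCCCCc1cc(OC)cc(Oc2cc(OCc3ccccc3)c(C(=O)O)c(CCCCCCC)c2OC)c1C(=O)O
F13 | step 8 | 6-bromo-N,N-diethyl-2-heptyl-3-methoxy-4-[(triisopropylsilyl)oxy]benzamide | CCCCCCCc1c(OC)c(O[Si](C(C)C)(C(C)C)C(C)C)cc(Br)c1C(=O)N(CC)CC
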